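**Retrosynthetic overview**

- The strategy rests on ring A (C4a, C5, C6, C7, C8, C8a). It carries a para pair of oxygens, free OH at C5 and OMe at C8, with C6–H and C7–O between them, and it is fused on the C4a=C8a bond of the 3-oxy-2-aryl-4-pyranone (ring C). This is the substitution that a 3-alkoxy-4-methoxycyclobutenone leaves when it expands across the C5=C6 bond of a monocyclic γ-pyrone: ketene carbon to C5, carbinol carbon to C8, alkoxy carbon to C7, CH to C6.
- Last disconnections: the two fluoride-labile groups on O3 and O7, then the C4a–C5 bond of ring A, leading back to a 4-methoxy-4-(pyranonyl)cyclobutenone.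
- The C8–C8a bond is cut next: a C6-metalated 2-aryl-3-silyloxy-4-pyranone adds to a semisquarate, and the alkoxide is methylated.
- The arylpyranone comes from pyromeconic acid (bromination, silylation, Suzuki–Miyaura coupling with a prenyloxyphenyl boronate); the semisquarate comes from squaric acid through its bis(2-trimethylsilylethyl) ester.
- Ring order: ring C is bought, ring B is attached at C2, the four-membered ring is attached at the future C8a, and ring A is closed last.

Key step: step 10

Remark: the target has no stereocentre; the sp3 carbons created on the way (in 12, 15, 16 and 18) are racemic and are destroyed again, and "prenyl" denotes 3-methylbut-2-en-1-yl.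

**Route**

Step 1
Reactants: 1 3-hydroxy-4H-pyran-4-one (pyromeconic acid)
Product: 2 2-bromo-3-hydroxy-4H-pyran-4-one
Conditions: NBS (1.05 equiv), MeCN, 0 °C to rt, dark
Reagents that add atoms: N-bromosuccinimide, O=C1CCC(=O)N1Br
Why: electrophilic bromination of a diosphenol, in which the 3-OH makes C2 the β-carbon of an enol, so substitution should occur there (as in maltol-type 3-hydroxy-4-pyranones) and not at C5 or C6.

Step 2
Reactants: 2 2-bromo-3-hydroxy-4H-pyran-4-one
Product: 3 2-bromo-3-(triisopropylsilyloxy)-4H-pyran-4-one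
Conditions: TIPSOTf (1.2 equiv), 2,6-lutidine (1.5 equiv), CH2Cl2, 0 °C
Reagents that add atoms: triisopropylsilyl trifluoromethanesulfonate, CC(C)[Si](OS(=O)(=O)C(F)(F)F)(C(C)C)C(C)C
Why: O-silylation of the acidic enolic OH with a silyl triflate and a hindered pyridine base; the bulky TIPS ether should survive the later aqueous base, the lithium amide and 105 °C, and it falls to fluoride at the end.

Step 3
Reactants: 4 4-hydroxyphenylboronic acid pinacol ester; 5 prenyl bromide
Product: 6 4-(prenyloxy)phenylboronic acid pinacol ester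
Conditions: K2CO3 (1.5 equiv), acetone, 50 °C
Reagents that add atoms: none
Why: Williamson etherification of the phenoxide by SN2 at the primary allylic bromide, under carbonate conditions that the pinacol boronate tolerates.

Step 4
Reactants: 3 2-bromo-3-(triisopropylsilyloxy)-4H-pyran-4-one; 6 4-(prenyloxy)phenylboronic acid pinacol ester
Product: 7 2-[4-(prenyloxy)phenyl]-3-(triisopropylsilyloxy)-4H-pyran-4-one
Conditions: Pd(dppf)Cl2 (5 mol %), K3PO4 (2 equiv), 1,4-dioxane/H2O 10:1, 60 °C, argon
Reagents that add atoms: none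
Why: Suzuki–Miyaura coupling at a vinylogous acyl bromide, which adds readily to zerovalent palladium, with a weak phosphate base, little water and moderate heat so that the silyl and prenyl ethers stay intact.

Step 5
Reactants: 8 squaric acid
Product: 9 squaryl dichloride (3,4-dichlorocyclobut-3-ene-1,2-dione)
Conditions: (COCl)2 (2.2 equiv), DMF (cat.), CH2Cl2, rt to 40 °C; evaporate, use crude
Reagents that add atoms: oxalyl chloride, ClC(=O)C(=O)Cl
Why: Vilsmeier-type chlorination of the two vinylogous acid OH groups, the standard preparation of squaryl dichloride, driven by loss of CO, CO2 and HCl.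

Step 6
Reactants: 9 squaryl dichloride; 10 2-(trimethylsilyl)ethanol (2.1 equiv)
Product: 11 bis[2-(trimethylsilyl)ethyl] squarate
Conditions: 2,6-lutidine (2.2 equiv), CH2Cl2, −20 to 0 °C
Reagents that add atoms: none
Why: double addition–elimination of the alcohol at the vinylogous acid chloride carbons, with a non-nucleophilic base removing HCl before it can fragment the acid-sensitive β-silylethyl groups.

Step 7
Reactants: 11 bis[2-(trimethylsilyl)ethyl] squarate
Product: 12 4-hydroxy-2,3-bis[2-(trimethylsilyl)ethoxy]cyclobut-2-en-1-one (racemic)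
Conditions: LiAlH(OtBu)3 (1.1 equiv), THF, −78 °C; aqueous work-up
Reagents that add atoms: none
Why: mono-reduction of a squarate ester by a mild, bulky hydride that should stop at the 1,2-adduct at low temperature; the carbinol stereocentre is racemic and is lost in step 8.

Step 8
Reactants: 12 4-hydroxy-2,3-bis[2-(trimethylsilyl)ethoxy]cyclobut-2-en-1-one
Product: 13 3-[2-(trimethylsilyl)ethoxy]cyclobut-3-ene-1,2-dione (semisquarate)
Conditions: 12 M aq HCl (cat.), CH2Cl2, rt, brief; NaHCO3 wash
Reagents that add atoms: water, O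
Why: acid-catalysed 1,3-transposition (ionisation of the allylic carbinol to an alkoxy-stabilised cyclobutenyl cation, water capture at the distal alkoxy carbon, loss of one molecule of the alcohol), the established route from reduced squarates to semisquarates, with acid contact kept short for the β-silylethyl group.

Step 9
Reactants: 7 2-[4-(prenyloxy)phenyl]-3-(triisopropylsilyloxy)-4H-pyran-4-one; 13 3-[2-(trimethylsilyl)ethoxy]cyclobut-3-ene-1,2-dione
Product: 16 4-methoxy-4-{4-oxo-6-[4-(prenyloxy)phenyl]-5-(triisopropylsilyloxy)-4H-pyran-2-yl}-3-[2-(trimethylsilyl)ethoxy]cyclobut-2-en-1-one (racemic), via lithiopyranone 14 (not isolated), via lithium alkoxide 15 (not isolated)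
Conditions: lithium 2,2,6,6-tetramethylpiperidide (LiTMP, 1.05 equiv, from the amine and n-butyllithium), THF, −78 °C, 10 min; cannulate into 13 (1.2 equiv), THF, −78 °C; MeOTf (1.5 equiv), −78 to −40 °C; Et3N, then aq NaHCO3
Reagents that add atoms: methyl trifluoromethanesulfonate, COS(=O)(=O)C(F)(F)F
Why: C–H lithiation α to the ring oxygen of the γ-pyrone (the position that LiTMP lithiates at C2 of chromones) followed by 1,2-addition to the ketone-type carbonyl of the semisquarate, the one next to the alkoxy carbon and not the vinylogous ester carbonyl, and O-methylation of the tertiary lithium alkoxide in the same flask as in the usual preparation of 4-alkoxycyclobutenones; the quaternary carbon forms racemic, and the cold amine quench removes excess MeOTf before it can methylate the pyranone carbonyl.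

Step 10
Reactants: 16 4-methoxy-4-{4-oxo-6-[4-(prenyloxy)phenyl]-5-(triisopropylsilyloxy)-4H-pyran-2-yl}-3-[2-(trimethylsilyl)ethoxy]cyclobut-2-en-1-one
Product: 19 5-hydroxy-8-methoxy-4'-prenyloxy-3-(triisopropylsilyloxy)-7-[2-(trimethylsilyl)ethoxy]flavone, via dienylketene 17 (not isolated), via 4a-H dienone 18 (not isolated)
Conditions: toluene (0.01 M, degassed), 105 °C, argon
Reagents that add atoms: none
Why: Thermal conrotatory 4π opening of the cyclobutenone C1–C4 bond should give the (Z)-dienylketene 17, whose electrophilic ketene carbon bonds to the nucleophilic, enol-ether-type C5 of the pyranone in a disrotatory 6π electrocyclisation to dienone 18, and enolisation of the 4a-H then gives the C5 phenol, hydrogen-bonded to C4=O. The closest known reaction type is the Moore–Liebeskind benzannulation of 4-alkenyl and 4-heteroaryl (for example 2-furyl) 4-alkoxycyclobutenones to hydroquinone monoethers, with the weakly aromatic pyranone C5=C6 bond taking the part of an α-oxy alkenyl arm. Ring A is closed by this 6π electrocyclisation, which forms the C4a–C5 bond on the pyranone carbon pair that becomes C4a and C8a. No stereocentre results, since the racemic quaternary carbon of 16 and C4a of 18 both end as aromatic carbons. The step needs the pyranonyl group to rotate inward, which the outward preference of the C4 methoxy donor secures, and it needs intramolecular ketene capture, which high dilution favours. The earlier O-methylation fixes C8 as OMe, leaves C5 as the only free phenol and excludes oxidation to a quinone, and 105 °C lies below the onset of the aryl prenyl ether Claisen rearrangement.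

Step 11
Reactants: 19 5-hydroxy-8-methoxy-4'-prenyloxy-3-(triisopropylsilyloxy)-7-[2-(trimethylsilyl)ethoxy]flavone
Product: 20 3,5,7-trihydroxy-8-methoxy-4'-prenyloxyflavone (target)
Conditions: tetrabutylammonium fluoride (TBAF, 4 equiv), THF, 0 to 40 °C, argon, dark; aq NH4Cl
Reagents that add atoms: none
Why: fluoride should cleave the enol TIPS ether directly and fragment the β-silylethyl ether (loss of fluorotrimethylsilane and ethylene), because the 7-oxide, a vinylogous carboxylate para to C4=O, is a good leaving group; the methyl and prenyl ethers are inert, and with no acid present neither prenyl cleavage nor Wessely–Moser isomerisation of ring A is possible.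

**Compound list**

1 | 3-hydroxy-4H-pyran-4-one (pyromeconic acid) | O=c1ccocc1O | starting material
2 | 2-bromo-3-hydroxy-4H-pyran-4-one | O=c1ccoc(Br)c1O | intermediate
3 | 2-bromo-3-(triisopropylsilyloxy)-4H-pyran-4-one | O=c1ccoc(Br)c1O[Si](C(C)C)(C(C)C)C(C)C | intermediate
4 | 4-hydroxyphenylboronic acid pinacol ester | CC1(C)OB(c2ccc(O)cc2)OC1(C)C | starting material
5 | prenyl bromide | CC(C)=CCBr | starting material
6 | 4-(prenyloxy)phenylboronic acid pinacol ester | CC(C)=CCOc1ccc(cc1)B1OC(C)(C)C(C)(C)O1 | intermediate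
7 | 2-[4-(prenyloxy)phenyl]-3-(triisopropylsilyloxy)-4H-pyran-4-one | CC(C)=CCOc1ccc(cc1)-c1occc(=O)c1O[Si](C(C)C)(C(C)C)C(C)C | intermediate
8 | squaric acid | OC1=C(O)C(=O)C1=O | starting material
9 | squaryl dichloride | ClC1=C(Cl)C(=O)C1=O | intermediate
10 | 2-(trimethylsilyl)ethanol | C[Si](C)(C)CCO | starting material
11 | bis[2-(trimethylsilyl)ethyl] squarate | C[Si](C)(C)CCOC1=C(OCC[Si](C)(C)C)C(=O)C1=O | intermediate
12 | 4-hydroxy-2,3-bis[2-(trimethylsilyl)ethoxy]cyclobut-2-en-1-one (racemic) | C[Si](C)(C)CCOC1=C(OCC[Si](C)(C)C)C(O)C1=O | intermediate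
13 | 3-[2-(trimethylsilyl)ethoxy]cyclobut-3-ene-1,2-dione | C[Si](C)(C)CCOC1=CC(=O)C1=O | intermediate
14 | 6-lithio-2-[4-(prenyloxy)phenyl]-3-(triisopropylsilyloxy)-4H-pyran-4-one | [Li]c1cc(=O)c(O[Si](C(C)C)(C(C)C)C(C)C)c(o1)-c1ccc(OCC=C(C)C)cc1 | intermediate
15 | lithium alkoxide of the 4-hydroxy-4-(pyranonyl)cyclobutenone (racemic) | [Li]OC1(C(=O)C=C1OCC[Si](C)(C)C)c1cc(=O)c(O[Si](C(C)C)(C(C)C)C(C)C)c(o1)-c1ccc(OCC=C(C)C)cc1 | intermediate
16 | 4-methoxy-4-{4-oxo-6-[4-(prenyloxy)phenyl]-5-(triisopropylsilyloxy)-4H-pyran-2-yl}-3-[2-(trimethylsilyl)ethoxy]cyclobut-2-en-1-one (racemic) | COC1(C(=O)C=C1OCC[Si](C)(C)C)c1cc(=O)c(O[Si](C(C)C)(C(C)C)C(C)C)c(o1)-c1ccc(OCC=C(C)C)cc1 | intermediate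
17 | (Z)-4-methoxy-4-(pyranonyl)-3-[2-(trimethylsilyl)ethoxy]buta-1,3-dien-1-one (dienylketene) | O=C=C/C(OCC[Si](C)(C)C)=C(OC)\c1cc(=O)c(O[Si](C(C)C)(C(C)C)C(C)C)c(o1)-c1ccc(OCC=C(C)C)cc1 | intermediate
18 | 8-methoxy-2-[4-(prenyloxy)phenyl]-3-(triisopropylsilyloxy)-7-[2-(trimethylsilyl)ethoxy]-4aH-chromene-4,5-dione (racemic) | COC1=C2OC(-c3ccc(OCC=C(C)C)cc3)=C(O[Si](C(C)C)(C(C)C)C(C)C)C(=O)C2C(=O)C=C1OCC[Si](C)(C)C | intermediate
19 | 5-hydroxy-8-methoxy-4'-prenyloxy-3-(triisopropylsilyloxy)-7-[2-(trimethylsilyl)ethoxy]flavone | COc1c(OCC[Si](C)(C)C)cc(O)c2c(=O)c(O[Si](C(C)C)(C(C)C)C(C)C)c(-c3ccc(OCC=C(C)C)cc3)oc12 | intermediate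
20 | 3,5,7-trihydroxy-8-methoxy-4'-prenyloxyflavone | COc1c(O)cc(O)c2c(=O)c(O)c(-c3ccc(OCC=C(C)C)cc3)oc12 | target

**Step count**

Total: 11 steps. Longest linear sequence: 7 steps (steps 5, 6, 7, 8, 9, 10, 11, from squaric acid).

**Steps most likely to fail**

1. Step 10. The pyranone terminus is less nucleophilic than the usual alkenyl or furyl arms, so ketene capture may be too slow at a temperature the prenyl ether tolerates. Intermolecular ketene reactions would then compete, and forcing the temperature would start the aromatic Claisen rearrangement. Fallback: install the prenyl group after ring A, so the ring expansion can be run much hotter. The fallback sets out from 3 and comes back at 19.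
 - Compound 3 is coupled with bought 4-(benzyloxy)phenylboronic acid under the step 4 conditions to give 2-[4-(benzyloxy)phenyl]-3-(triisopropylsilyloxy)-4H-pyran-4-one F1.
 - The step 9 protocol with 13 gives the benzyloxy analogue of the methoxycyclobutenone F2.
 - F2 is heated in degassed xylene or mesitylene at 140 to 160 °C, now without any allyl-type aryl ether, to give 4'-benzyloxy-5-hydroxy-8-methoxy-3-(triisopropylsilyloxy)-7-[2-(trimethylsilyl)ethoxy]flavone F3.
 - Hydrogenolysis (H2, palladium on carbon, EtOAc) gives the 4',5-dihydroxy flavone F4.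
 - The 4'-OH of F4 is alkylated with 5 and K2CO3 in acetone to give 19; the chelated 5-OH should not react.

2. Step 9. The lithiated pyranone may add to unmetalated pyranone at C6, deprotonation may compete at C5, or the pyranone carbonyl may be methylated. Fallback: generate the organometallic by halogen–metal exchange and methylate separately. The fallback sets out from 7 and comes back at 16.
 - Compound 7 is zincated at C6 with TMPZnCl·LiCl (TMP = 2,2,6,6-tetramethylpiperidide) in THF to give the non-nucleophilic pyranonylzinc chloride F5.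
 - Iodine converts F5 into 6-iodo-2-[4-(prenyloxy)phenyl]-3-(triisopropylsilyloxy)-4H-pyran-4-one F6.
 - Iodine–magnesium exchange with iPrMgCl·LiCl at −78 °C gives the pyranonylmagnesium chloride F7, free of amine and of unmetalated pyranone.
 - Addition of F7 to 13 and an NH4Cl quench give the 4-hydroxy-4-(pyranonyl)cyclobutenone F8.
 - F8 is methylated with MeI and Ag2O to give 16.

3. Step 8. The β-silylethyl group may be lost by acid-induced fragmentation to ethylene during the collapse to the dione. Fallback: an acid-free route to 13 that sets out from 9 and comes back at 13.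
 - One equivalent of 10 with 2,6-lutidine at −78 °C gives 3-chloro-4-[2-(trimethylsilyl)ethoxy]cyclobut-3-ene-1,2-dione F9.
 - The vinylogous acyl chloride of F9 is reduced to C–H with Bu3SnH and catalytic Pd(PPh3)4 (insertion of zerovalent palladium into the C–Cl bond, then hydride transfer) to give 13.

**Further compounds**

F1 | step 10 | 2-[4-(benzyloxy)phenyl]-3-(triisopropylsilyloxy)-4H-pyran-4-one | O=c1ccoc(-c2ccc(OCc3ccccc3)cc2)c1O[Si](C(C)C)(C(C)C)C(C)C
F2 | step 10 | 4-{6-[4-(benzyloxy)phenyl]-4-oxo-5-(triisopropylsilyloxy)-4H-pyran-2-yl}-4-methoxy-3-[2-(trimethylsilyl)ethoxy]cyclobut-2-en-1-one (racemic) | COC1(C(=O)C=C1OCC[Si](C)(C)C)c1cc(=O)c(O[Si](C(C)C)(C(C)C)C(C)C)c(o1)-c1ccc(OCc2ccccc2)cc1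
F3 | step 10 | 4'-benzyloxy-5-hydroxy-8-methoxy-3-(triisopropylsilyloxy)-7-[2-(trimethylsilyl)ethoxy]flavone | COc1c(OCC[Si](C)(C)C)cc(O)c2c(=O)c(O[Si](C(C)C)(C(C)C)C(C)C)c(-c3ccc(OCc4ccccc4)cc3)oc12
F4 | step 10 | 4',5-dihydroxy-8-methoxy-3-(triisopropylsilyloxy)-7-[2-(trimethylsilyl)ethoxy]flavone | COc1c(OCC[Si](C)(C)C)cc(O)c2c(=O)c(O[Si](C(C)C)(C(C)C)C(C)C)c(-c3ccc(O)cc3)oc12
F5 | step 9 | {4-oxo-6-[4-(prenyloxy)phenyl]-5-(triisopropylsilyloxy)-4H-pyran-2-yl}zinc chloride | Cl[Zn]c1cc(=O)c(O[Si](C(C)C)(C(C)C)C(C)C)c(o1)-c1ccc(OCC=C(C)C)cc1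
F6 | step 9 | 6-iodo-2-[4-(prenyloxy)phenyl]-3-(triisopropylsilyloxy)-4H-pyran-4-one | Ic1cc(=O)c(O[Si](C(C)C)(C(C)C)C(C)C)c(o1)-c1ccc(OCC=C(C)C)cc1
F7 | step 9 | {4-oxo-6-[4-(prenyloxy)phenyl]-5-(triisopropylsilyloxy)-4H-pyran-2-yl}magnesium chloride | Cl[Mg]c1cc(=O)c(O[Si](C(C)C)(C(C)C)C(C)C)c(o1)-c1ccc(OCC=C(C)C)cc1
F8 | step 9 | 4-hydroxy-4-{4-oxo-6-[4-(prenyloxy)phenyl]-5-(triisopropylsilyloxy)-4H-pyran-2-yl}-3-[2-(trimethylsilyl)ethoxy]cyclobut-2-en-1-one (racemic) | OC1(C(=O)C=C1OCC[Si](C)(C)C)c1cc(=O)c(O[Si](C(C)C)(C(C)C)C(C)C)c(o1)-c1ccc(OCC=C(C)C)cc1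
F9 | step 8 | 3-chloro-4-[2-(trimethylsilyl)ethoxy]cyclobut-3-ene-1,2-dione | C[Si](C)(C)CCOC1=C(Cl)C(=O)C1=O
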